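**Retrosynthetic overview**

1. The aryl ether is made last: Mitsunobu inversion at the benzylic carbinol of the bicyclic lactone alcohol by the 7-OH of (2S)-pinocembrin joins the two halves.
2. The γ-lactone is read as the Baeyer–Villiger product of a cyclobutanone: oxygen is inserted between the carbonyl carbon and the ring-fusion CH, so the lactone C–O bond is a temporary C–C bond one step earlier.
3. Key disconnection: one intramolecular ketene–vinyl ether [2+2] cycloaddition forms the acyl carbon–CH2 bond and the bond between the two ring-fusion carbons, closing the cyclobutanone and the oxolane together. Enabling feature: in the 2,6-dioxabicyclo[3.3.0]octan-3-one the oxolane oxygen sits on the ring-fusion carbon β to the lactone carbonyl, so this carbon and the lactone α-CH2 are the two carbons of an O-vinyl group, while the carbonyl carbon and the γ ring-fusion carbon are the two carbons of a ketene, tied to the vinyl ether oxygen by the CH2–CH part of the oxolane.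
4. The acyclic γ-vinyloxy acid carrying the erythro PhCH(OPMB)–CH(O) unit comes from an erythro epoxy alcohol (Sharpless kinetic resolution) by epoxide opening with cyanomethyllithium, O-vinylation and nitrile hydrolysis.
5. Ring order: oxolane and four-membered ring together (step 6), then the γ-lactone by ring expansion (step 7); the flavanone rings are bought intact.

Key step: step 6

Remark: the target SMILES is read as (3aR,5S,6aR) in the bicyclic lactone, (S) at the benzylic ether carbon and (2S) in the flavanone; natural (2S)-pinocembrin and racemic 1-phenylprop-2-en-1-ol are taken as purchasable.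

**Route**

Step 1
Reactants: 1 rac-1-phenylprop-2-en-1-ol
Product: 2 (R)-[(2S)-oxiran-2-yl](phenyl)methanol
Conditions: Ti(OiPr)4 (20 mol%), D-(−)-diisopropyl tartrate (24 mol%), t-BuOOH (0.45 equiv, anhydrous), 4 Å molecular sieves, CH2Cl2, −20 °C; stopped near 45% conversion, unreacted (R)-1 removed by chromatography
Reagents that add atoms: tert-butyl hydroperoxide CC(C)(C)OO
Why: Sharpless kinetic resolution (titanium–tartrate asymmetric epoxidation): with the D-(−)-tartrate the (S)-enantiomer of 1 should be epoxidised much faster than the (R)-enantiomer and on the alkene face that gives the erythro (anti) epoxy alcohol, so both stereocentres of 2 are set by the catalyst.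

Step 2
Reactants: 2 (R)-[(2S)-oxiran-2-yl](phenyl)methanol
Product: 3 (2S)-2-[(R)-[(4-methoxyphenyl)methoxy](phenyl)methyl]oxirane
Conditions: NaH, 4-methoxybenzyl chloride, Bu4NI (cat.), THF/DMF, 0 °C to rt
Reagents that add atoms: 4-methoxybenzyl chloride COc1ccc(CCl)cc1
Why: Williamson etherification of the sodium alkoxide with the benzylic chloride (iodide-catalysed); O-alkylation at 0 °C is expected to outrun Payne rearrangement of the epoxy alkoxide, and neither stereocentre is touched.

Step 3
Reactants: 3 (2S)-2-[(R)-[(4-methoxyphenyl)methoxy](phenyl)methyl]oxirane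
Product: 4 (4S,5R)-4-hydroxy-5-[(4-methoxyphenyl)methoxy]-5-phenylpentanenitrile
Conditions: MeCN, n-BuLi, THF, −78 °C; then 3, −78 °C to rt; aq NH4Cl
Reagents that add atoms: acetonitrile CC#N
Why: SN2 opening of the terminal epoxide at its unsubstituted CH2 carbon by cyanomethyllithium (nitrile-anion alkylation); the C–O bond of the oxirane CH is retained, so its configuration carries over unchanged into the secondary alcohol.

Step 4
Reactants: 4 (4S,5R)-4-hydroxy-5-[(4-methoxyphenyl)methoxy]-5-phenylpentanenitrile
Product: 5 (4S,5R)-4-(ethenyloxy)-5-[(4-methoxyphenyl)methoxy]-5-phenylpentanenitrile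
Conditions: [Ir(cod)Cl]2 (2 mol%), Na2CO3 (0.6 equiv), vinyl acetate (3 equiv), toluene, 100 °C
Reagents that add atoms: vinyl acetate CC(=O)OC=C
Why: Iridium-catalysed transfer vinylation (alkoxide addition to vinyl acetate at iridium followed by β-acetate elimination) converts the secondary hydroxyl into the vinyl ether under weakly basic conditions that the nitrile and the PMB ether tolerate; no stereocentre is involved.

Step 5
Reactants: 5 (4S,5R)-4-(ethenyloxy)-5-[(4-methoxyphenyl)methoxy]-5-phenylpentanenitrile
Product: 7 (4S,5R)-4-(ethenyloxy)-5-[(4-methoxyphenyl)methoxy]-5-phenylpentanoic acid, via primary amide 6 (not isolated)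
Conditions: KOH (10 equiv), EtOH/H2O, reflux; then 0 °C, 1 M HCl to pH about 5.5, extraction; acid used at once
Reagents that add atoms: water O; potassium hydroxide [K+].[OH-]
Why: Alkaline nitrile hydrolysis through the primary amide; vinyl ether and PMB ether are inert to hydroxide, the etherified γ-oxygen cannot lactonise, and the cold work-up at pH about 5.5 is chosen so that the acid-labile vinyl ether survives.

Step 6
Reactants: 7 (4S,5R)-4-(ethenyloxy)-5-[(4-methoxyphenyl)methoxy]-5-phenylpentanoic acid
Product: 10 (1R,3S,5R)-3-[(R)-[(4-methoxyphenyl)methoxy](phenyl)methyl]-2-oxabicyclo[3.2.0]heptan-6-one, via acyloxypyridinium salt 8 (not isolated), via ketene 9 (not isolated)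
Conditions: 2-chloro-1-methylpyridinium iodide (1.5 equiv), Et3N (5 equiv), MeCN, reflux; 7 added slowly (final about 0.005 M)
Reagents that add atoms: none
Why: The carboxylate is O-activated as the 2-acyloxypyridinium salt 8, Et3N removes an α-proton to give the aldoketene 9, and 9 undergoes a thermal intramolecular ketene–alkene [2+2] cycloaddition with the tethered vinyl ether, the closest known reaction types being the intramolecular ketene/alkene cycloaddition to bicyclo[3.2.0]heptan-6-ones and the ketene/enol ether cycloaddition to 3-alkoxycyclobutanones. The cycloaddition is concerted but asynchronous: the electrophilic ketene carbonyl carbon bonds first to the nucleophilic CH2 terminus of the vinyl ether and the ketene α-carbon then closes onto the oxygen-stabilised internal carbon. The oxolane closes through the bond from the ketene α-carbon to the internal alkene carbon across the three-atom CH2–CH–O tether (fused mode, formally 5-exo-trig) and the cyclobutanone through the acyl carbon-to-CH2 bond, so both rings arise together. The two ring-fusion stereocentres are necessarily cis because both bonds form on one face of the vinyl ether; their sense relative to the existing carbinol centre is controlled by that centre, since the vinyl ether should react as its s-cis rotamer with the carbinol C–H eclipsing the vinyl group (1,3-allylic strain towards the CH2 terminus), so the tethered ketene reaches the alkene face opposite to the bulky CH(OPMB)Ph group, which ends up exo (trans to the four-membered ring) as the target requires. The step needs regioselectivity (fused against bridged adduct) and cyclisation in preference to ketene dimerisation; the ring oxygen on the internal alkene carbon secures the first, and the electron-rich alkene held three atoms away together with slow addition at high dilution secures the second.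

Step 7
Reactants: 10 (1R,3S,5R)-3-[(R)-[(4-methoxyphenyl)methoxy](phenyl)methyl]-2-oxabicyclo[3.2.0]heptan-6-one
Product: 11 (3aR,5S,6aR)-5-[(R)-[(4-methoxyphenyl)methoxy](phenyl)methyl]hexahydrofuro[3,2-b]furan-2-one
Conditions: mCPBA (1.2 equiv), NaHCO3, CH2Cl2, 0 °C
Reagents that add atoms: 3-chloroperoxybenzoic acid OOC(=O)c1cccc(Cl)c1
Why: Baeyer–Villiger oxidation: the strained cyclobutanone reacts selectively, the more substituted ring-fusion carbon migrates with retention of configuration so that oxygen is inserted between the carbonyl carbon and that carbon, giving the cis-fused γ-lactone of the target; the bicarbonate buffer protects the β-alkoxy ketone from acid.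

Step 8
Reactants: 11 (3aR,5S,6aR)-5-[(R)-[(4-methoxyphenyl)methoxy](phenyl)methyl]hexahydrofuro[3,2-b]furan-2-one
Product: 12 (3aR,5S,6aR)-5-[(R)-hydroxy(phenyl)methyl]hexahydrofuro[3,2-b]furan-2-one
Conditions: DDQ (1.5 equiv), CH2Cl2/pH 7 phosphate buffer, 0 °C to rt
Reagents that add atoms: none
Why: Oxidative cleavage of the PMB ether by DDQ (hydride abstraction from the electron-rich 4-methoxybenzylic CH2 and hydrolysis of the oxocarbenium ion) frees the benzylic alcohol with retention; lactone, oxolane and the unactivated phenyl-substituted C–H are expected to be untouched.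

Step 9
Reactants: 12 (3aR,5S,6aR)-5-[(R)-hydroxy(phenyl)methyl]hexahydrofuro[3,2-b]furan-2-one; 13 (2S)-pinocembrin [(2S)-5,7-dihydroxy-2-phenylchroman-4-one]
Product: 14 (2S)-5-hydroxy-7-{(S)-[(3aR,5S,6aR)-2-oxohexahydrofuro[3,2-b]furan-5-yl](phenyl)methoxy}-2-phenylchroman-4-one (CNP0152032.1)
Conditions: PPh3 (1.5 equiv), DIAD (1.5 equiv), 13 (1.2 equiv), THF, 0 °C to rt
Reagents that add atoms: none
Why: Mitsunobu etherification: the alkoxyphosphonium ion of 12 is displaced in an SN2 step by the phenoxide of 13 with inversion (R to S) at the benzylic carbon; the 7-OH is the acidic, non-chelated phenol (the 5-OH is hydrogen-bonded to the C-4 carbonyl) and the near-neutral conditions preserve the lactone and the base-sensitive C-2 centre of the flavanone.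

**Compound list**

1 | rac-1-phenylprop-2-en-1-ol | C=CC(O)c1ccccc1 | starting material
2 | (R)-[(2S)-oxiran-2-yl](phenyl)methanol | O[C@H](c1ccccc1)[C@@H]1CO1 | intermediate
3 | (2S)-2-[(R)-[(4-methoxyphenyl)methoxy](phenyl)methyl]oxirane | COc1ccc(CO[C@H](c2ccccc2)[C@@H]2CO2)cc1 | intermediate
4 | (4S,5R)-4-hydroxy-5-[(4-methoxyphenyl)methoxy]-5-phenylpentanenitrile | N#CCC[C@H](O)[C@H](OCc1ccc(OC)cc1)c1ccccc1 | intermediate
5 | (4S,5R)-4-(ethenyloxy)-5-[(4-methoxyphenyl)methoxy]-5-phenylpentanenitrile | N#CCC[C@H](OC=C)[C@H](OCc1ccc(OC)cc1)c1ccccc1 | intermediate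
6 | (4S,5R)-4-(ethenyloxy)-5-[(4-methoxyphenyl)methoxy]-5-phenylpentanamide (not isolated) | NC(=O)CC[C@H](OC=C)[C@H](OCc1ccc(OC)cc1)c1ccccc1 | intermediate
7 | (4S,5R)-4-(ethenyloxy)-5-[(4-methoxyphenyl)methoxy]-5-phenylpentanoic acid | OC(=O)CC[C@H](OC=C)[C@H](OCc1ccc(OC)cc1)c1ccccc1 | intermediate
8 | 2-{[(4S,5R)-4-(ethenyloxy)-5-[(4-methoxyphenyl)methoxy]-5-phenylpentanoyl]oxy}-1-methylpyridin-1-ium iodide (not isolated) | C[n+]1ccccc1OC(=O)CC[C@H](OC=C)[C@H](OCc1ccc(OC)cc1)c1ccccc1.[I-] | intermediate
9 | (4S,5R)-4-(ethenyloxy)-5-[(4-methoxyphenyl)methoxy]-5-phenylpent-1-en-1-one, the ketene (not isolated) | O=C=CC[C@H](OC=C)[C@H](OCc1ccc(OC)cc1)c1ccccc1 | intermediate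
10 | (1R,3S,5R)-3-[(R)-[(4-methoxyphenyl)methoxy](phenyl)methyl]-2-oxabicyclo[3.2.0]heptan-6-one | O=C1C[C@H]2O[C@H]([C@H](OCc3ccc(OC)cc3)c3ccccc3)C[C@H]21 | intermediate
11 | (3aR,5S,6aR)-5-[(R)-[(4-methoxyphenyl)methoxy](phenyl)methyl]hexahydrofuro[3,2-b]furan-2-one | O=C1C[C@H]2O[C@H]([C@H](OCc3ccc(OC)cc3)c3ccccc3)C[C@H]2O1 | intermediate
12 | (3aR,5S,6aR)-5-[(R)-hydroxy(phenyl)methyl]hexahydrofuro[3,2-b]furan-2-one | O=C1C[C@H]2O[C@H]([C@H](O)c3ccccc3)C[C@H]2O1 | intermediate
13 | (2S)-pinocembrin, (2S)-5,7-dihydroxy-2-phenylchroman-4-one | Oc1cc(O)c2c(c1)O[C@H](c1ccccc1)CC2=O | starting material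
14 | (2S)-5-hydroxy-7-{(S)-[(3aR,5S,6aR)-2-oxohexahydrofuro[3,2-b]furan-5-yl](phenyl)methoxy}-2-phenylchroman-4-one (CNP0152032.1) | O=C1C[C@H]2O[C@H]([C@@H](Oc3cc(O)c4c(c3)O[C@H](c3ccccc3)CC4=O)c3ccccc3)C[C@H]2O1 | target

**Step count and risks**

Total step count: 9. Longest linear sequence: 9 steps (1 to 14); 13 is bought and enters in the last step.

Steps most likely to fail:

Step 6. The aldoketene may be lost to dimerisation before it cyclises, or the carbinol centre may discriminate the two alkene faces too weakly. Fallback: the ring is made first and a reactive ketene is added from outside. Setting out from hydroxy nitrile 4, reduction of the nitrile (iBu2AlH, CH2Cl2, −78 °C; aqueous potassium sodium tartrate) should give, after hydrolysis of the imine and ring closure, the lactol (5S)-5-[(R)-[(4-methoxyphenyl)methoxy](phenyl)methyl]oxolan-2-ol F1. Dehydration through its mesylate (MsCl, Et3N, CH2Cl2, −20 °C to reflux) should give the cyclic enol ether (2S)-2-[(R)-[(4-methoxyphenyl)methoxy](phenyl)methyl]-2,3-dihydrofuran F2. Intermolecular [2+2] cycloaddition of dichloroketene (Cl3CCOCl, zinc–copper couple, Et2O) on the face anti to the 2-substituent, with the acyl carbon bonding to the β-carbon of the enol ether, should give (1S,3S,5R)-7,7-dichloro-3-[(R)-[(4-methoxyphenyl)methoxy](phenyl)methyl]-2-oxabicyclo[3.2.0]heptan-6-one F3. Reductive dechlorination (Zn, NH4Cl, MeOH or Zn, AcOH, rt) comes back to the route at cyclobutanone 10.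

Step 9. The oxolane oxygen may participate at the activated benzylic carbon (ring expansion through an oxiranium ion), elimination may compete, and stereochemical integrity or site selectivity between the two phenols may be eroded. Fallback: activation and displacement are separated. Setting out from alcohol 12, sulfonylation (MsCl, Et3N, CH2Cl2, −20 °C) should give with retention (R)-[(3aR,5S,6aR)-2-oxohexahydrofuro[3,2-b]furan-5-yl](phenyl)methyl methanesulfonate F4, whose ionisation is retarded by the β-oxygen. Williamson-type SN2 displacement by the 7-phenoxide of 13 (Cs2CO3, 1 equiv, DMF, 0 °C to rt) with inversion comes back to the route at 14.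

Step 4. Vinyl transfer to the hindered secondary hydroxyl may be slow or incomplete, with competing O-acetylation. Fallback: the vinyl group is built by addition and elimination. Setting out from 4, base-catalysed conjugate addition of the alkoxide to phenyl vinyl sulfoxide (NaH cat., THF, 0 °C to rt) should give (4S,5R)-5-[(4-methoxyphenyl)methoxy]-5-phenyl-4-[2-(phenylsulfinyl)ethoxy]pentanenitrile F5. Thermal sulfoxide syn-elimination (toluene, NaHCO3, 110 °C) comes back to the route at vinyl ether 5.

Further compounds
F1 | step 6 | (5S)-5-[(R)-[(4-methoxyphenyl)methoxy](phenyl)methyl]oxolan-2-ol | OC1CC[C@H](O1)[C@H](OCc1ccc(OC)cc1)c1ccccc1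
F2 | step 6 | (2S)-2-[(R)-[(4-methoxyphenyl)methoxy](phenyl)methyl]-2,3-dihydrofuran | C1=CC[C@H](O1)[C@H](OCc1ccc(OC)cc1)c1ccccc1
F3 | step 6 | (1S,3S,5R)-7,7-dichloro-3-[(R)-[(4-methoxyphenyl)methoxy](phenyl)methyl]-2-oxabicyclo[3.2.0]heptan-6-one | O=C1C(Cl)(Cl)[C@H]2O[C@H]([C@H](OCc3ccc(OC)cc3)c3ccccc3)C[C@H]21
F4 | step 9 | (R)-[(3aR,5S,6aR)-2-oxohexahydrofuro[3,2-b]furan-5-yl](phenyl)methyl methanesulfonate | O=C1C[C@H]2O[C@H]([C@H](OS(C)(=O)=O)c3ccccc3)C[C@H]2O1
F5 | step 4 | (4S,5R)-5-[(4-methoxyphenyl)methoxy]-5-phenyl-4-[2-(phenylsulfinyl)ethoxy]pentanenitrile | N#CCC[C@H](OCCS(=O)c1ccccc1)[C@H](OCc1ccc(OC)cc1)c1ccccc1
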